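## Retrosynthetic overview

1. The target is two coumarins joined by one oxygen, from C-6 of unit A (a 7-hydroxycoumarin) to C-5 of unit B (a 6,7-dihydroxycoumarin). The last operations are oxidation of the C-2 methylene of a unit-A 2H-chromene to the lactone carbonyl, then cleavage of three methyl ethers.
2. Feature used: in the benzene ring of unit A, O-1 (on C-8a) stands para to the ether carbon C-6. Of the two carbons ortho to O-1, only C-4a is open (its neighbour is C-5–H), while C-8 is pinched between O-1 and the 7-oxygen. A propargyl group on O-1 can therefore pass its terminal carbon (future C-4) to C-4a and hand its CH2 (future C-2) back to O-1.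
3. Key disconnection: C-4a–C-4 and O-1–C-2 of the unit-A pyran ring, leading back to the aryl propargyl ether of an intact unit-B coumarin (propargyl Claisen shift, hydrogen shift, oxa-6π electrocyclisation).
4. Unit B: the lactone comes from a Z-selective olefination and lactonisation at 50 °C, because an E-cinnamate would close only near 200 °C, where the propargyl ether already reacts. The diaryl ether comes from SNAr of a 2-fluorobenzaldehyde by 2-methoxy-4-propargyloxyphenol. The O-1 oxygen of unit B comes from directed ortho-lithiation, borylation and oxidation.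
5. Ring order: both benzene rings are bought, the pyranone of unit B closes first (step 6), and the pyran of unit A closes second (step 7) and is raised to the pyranone in step 8.

Key step: step 7

Remark: the target has no stereocentre and its diaryl ether rotates freely, so the only stereochemical element to control is the Z alkene of the cinnamate intermediates.

## Route

Step 1
Reactants: 1 2-fluoro-3,4-dimethoxybenzaldehyde
Product: 5 2-fluoro-6-hydroxy-3,4-dimethoxybenzaldehyde, via lithium amino alkoxide 2 (not isolated), via C-6 aryllithium 3 (not isolated), via formyl arylboronic acid 4 (not isolated)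
Conditions: LiN(Me)CH2CH2NMe2 (from MeNHCH2CH2NMe2 + n-BuLi), THF, −20 °C; n-BuLi (2 equiv), −20 °C; B(OMe)3, −78 °C → rt; AcOH, 30% H2O2 (in portions until 4 is consumed), 0 °C
Reagents that add atoms: hydrogen peroxide OO (the phenol oxygen of 5); into intermediates only: lithium N,N,N'-trimethylethylenediamide [Li]N(C)CCN(C)C (2, 3), trimethyl borate COB(OC)OC and water O (4)
Why: α-Amino-alkoxide-directed ortho-lithiation followed by borylation and peroxide oxidation: the diamine arm of 2 chelates n-BuLi and delivers it to C-6–H, the only C–H ortho to the masked formyl group (C-2 carries fluorine and C-5–H beside the 4-methoxy group lies outside the chelate), and the acetic-acid-buffered peroxide should convert the C–B bond by 1,2-aryl shift much faster than a Dakin reaction could attack the new salicylaldehyde.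

Step 2
Reactants: 5 2-fluoro-6-hydroxy-3,4-dimethoxybenzaldehyde
Product: 6 2-fluoro-3,4-dimethoxy-6-(methoxymethoxy)benzaldehyde
Conditions: MOMCl, i-Pr2NEt, CH2Cl2, 0 °C → rt
Reagents that add atoms: chloromethyl methyl ether COCCl
Why: Acetal-type O-alkylation of the phenol (MOM protection), needed because a free ortho-phenoxide would push charge into the ring and shut down the substitution of step 4, while the MOM ether withstands hot carbonate and the phosphonate anion used later.

Step 3
Reactants: 7 2-methoxyhydroquinone (2-methoxybenzene-1,4-diol); 8 propargyl bromide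
Product: 9 2-methoxy-4-(prop-2-yn-1-yloxy)phenol
Conditions: K2CO3 (1.0 equiv), 8 (1.0 equiv), degassed acetone, Ar, rt → 40 °C
Reagents that add atoms: propargyl bromide 8 C#CCBr
Why: Williamson ether synthesis under base-limited conditions: the 4-OH is meta to the methoxy group, hence the more acidic one, and is unhindered, whereas the 1-OH is hydrogen-bonded to and screened by the neighbouring methoxy group, so mono-alkylation should fall mainly on O-4, with bis-ether and isomer removed by chromatography.

Step 4
Reactants: 6 2-fluoro-3,4-dimethoxy-6-(methoxymethoxy)benzaldehyde; 9 2-methoxy-4-(prop-2-yn-1-yloxy)phenol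
Product: 10 3,4-dimethoxy-6-(methoxymethoxy)-2-[2-methoxy-4-(prop-2-yn-1-yloxy)phenoxy]benzaldehyde
Conditions: Cs2CO3, DMF, 110 °C, Ar
Reagents that add atoms: none
Why: Nucleophilic aromatic substitution by addition–elimination: the phenoxide of 9 adds to C-2 of 6, the charge of the Meisenheimer adduct is taken up by the ortho formyl group, fluoride is the best leaving group for this mechanism, and 110 °C lies well below the onset of the propargyl Claisen rearrangement.

Step 5
Reactants: 10 the diaryl ether aldehyde; 11 ethyl 2-(diphenoxyphosphoryl)acetate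
Product: 12 ethyl (2Z)-3-{3,4-dimethoxy-6-(methoxymethoxy)-2-[2-methoxy-4-(prop-2-yn-1-yloxy)phenoxy]phenyl}prop-2-enoate
Conditions: 11 (1.2 equiv), NaH (1.1 equiv), THF, 0 °C; then 10, −78 → 0 °C
Reagents that add atoms: ethyl 2-(diphenoxyphosphoryl)acetate 11 CCOC(=O)CP(=O)(Oc1ccccc1)Oc1ccccc1
Why: Z-selective Horner–Wadsworth–Emmons olefination (Ando modification): the electron-poor diphenyl phosphonate makes collapse of the kinetically favoured syn adduct faster than its reversal, so the Z-cinnamate should prevail, and the preformed stabilised carbanion is too weak a base to touch the terminal alkyne.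

Step 6
Reactants: 12 the Z-cinnamate MOM ether
Product: 14 5-[2-methoxy-4-(prop-2-yn-1-yloxy)phenoxy]-6,7-dimethoxy-2H-chromen-2-one, via free Z-hydroxycinnamate 13 (not isolated)
Conditions: 3 M HCl, THF, 50 °C
Reagents that add atoms: none
Why: Acid hydrolysis of the MOM acetal frees the phenol of 13, which the Z alkene holds next to the ester, so the pyranone of unit B closes by spontaneous intramolecular transesterification (lactonisation), while aryl propargyl and aryl methyl ethers are inert to dilute HCl.

Step 7
Reactants: 14 5-[2-methoxy-4-(prop-2-yn-1-yloxy)phenoxy]-6,7-dimethoxy-2H-chromen-2-one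
Product: 18 5-[(7-methoxy-2H-chromen-6-yl)oxy]-6,7-dimethoxy-2H-chromen-2-one, via allenyl cyclohexadienone 15 (not isolated), via ortho-allenylphenol 16 (not isolated), via ortho-quinone methide 17 (not isolated)
Conditions: PhNEt2 (degassed, 0.05 M), 210 °C, Ar
Reagents that add atoms: none
Why: Heating sets off an aromatic propargyl Claisen rearrangement, a concerted [3,3] shift in which the O–CH2 bond breaks while the alkyne terminus bonds to C-4a, and the allenyl dienone 15 re-aromatises by enolisation to the ortho-allenylphenol 16. A [1,5]-hydrogen shift from the phenol oxygen to the central allene carbon then gives the Z-configured ortho-quinone methide 17, whose O=C–C=C–C=C array closes the pyran ring of unit A by a thermal, disrotatory oxa-6π electrocyclisation that forms O-1–C-2 and restores the arene. The closest known reaction type is the thermal conversion of aryl propargyl ethers into 2H-chromenes in high-boiling aniline solvents, which is well established for 3,4-dialkoxyphenyl ethers. No stereocentre survives, since the sp3 carbon of 15 is lost on enolisation and 18 is achiral. The step needs regioselectivity between the two carbons ortho to O-1: C-4a has only C-5–H beside it and lies para to the donating 7-methoxy group, whereas C-8 is squeezed between O-1 and the 7-methoxy group, whose methyl is turned toward C-8 by the bulky 6-aryloxy neighbour. The absence of a strong base (no fluoride, no alkoxide) keeps 16 from diverting to a 2-methylbenzofuran, and the diaryl ether, the methyl ethers and the lactone of unit B have no bond that is labile at this temperature.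

Step 8
Reactants: 18 5-[(7-methoxy-2H-chromen-6-yl)oxy]-6,7-dimethoxy-2H-chromen-2-one
Product: 19 5-[(7-methoxy-2-oxo-2H-chromen-6-yl)oxy]-6,7-dimethoxy-2H-chromen-2-one
Conditions: pyridinium chlorochromate [C5H5NH][CrO3Cl] (5 equiv), Celite, CH2Cl2, reflux
Reagents that add atoms: pyridinium chlorochromate [O-][Cr](=O)(=O)Cl.c1cc[nH+]cc1
Why: Allylic oxidation of a 2H-chromene to a coumarin by hexavalent chromium, a known conversion: the C-2 methylene is activated by both O-1 and the C-3–C-4 alkene, loss of hydride gives a benzopyrylium chromate that collapses to the lactol level and is oxidised on to the lactone, and unit B offers no C–H of this kind.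

Step 9
Reactants: 19 5-[(7-methoxy-2-oxo-2H-chromen-6-yl)oxy]-6,7-dimethoxy-2H-chromen-2-one
Product: 20 5-[(7-hydroxy-2-oxo-2H-chromen-6-yl)oxy]-6,7-dihydroxy-2H-chromen-2-one (CNP0197949.0)
Conditions: BBr3 (8 equiv), CH2Cl2, −78 °C → rt; H2O, 0 °C
Reagents that add atoms: none
Why: Lewis-acid cleavage of aryl methyl ethers: BBr3 binds each methoxy oxygen and bromide removes the methyl group by SN2, whereas the diaryl ether has no sp3 carbon to attack and both lactones are released unchanged when the borates are hydrolysed.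

## Compound list

1 | 2-fluoro-3,4-dimethoxybenzaldehyde | COc1ccc(C=O)c(F)c1OC | starting material
2 | lithium (2-fluoro-3,4-dimethoxyphenyl){[2-(dimethylamino)ethyl](methyl)amino}methanolate | COc1ccc(C(O[Li])N(C)CCN(C)C)c(F)c1OC | intermediate
3 | 6-lithio derivative of 2 | [Li]c1cc(OC)c(OC)c(F)c1C(O[Li])N(C)CCN(C)C | intermediate
4 | (3-fluoro-2-formyl-4,5-dimethoxyphenyl)boronic acid | OB(O)c1cc(OC)c(OC)c(F)c1C=O | intermediate
5 | 2-fluoro-6-hydroxy-3,4-dimethoxybenzaldehyde | COc1cc(O)c(C=O)c(F)c1OC | intermediate
6 | 2-fluoro-3,4-dimethoxy-6-(methoxymethoxy)benzaldehyde | COCOc1cc(OC)c(OC)c(F)c1C=O | intermediate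
7 | 2-methoxyhydroquinone | COc1cc(O)ccc1O | starting material
8 | propargyl bromide | C#CCBr | starting material
9 | 2-methoxy-4-(prop-2-yn-1-yloxy)phenol | C#CCOc1ccc(O)c(OC)c1 | intermediate
10 | 3,4-dimethoxy-6-(methoxymethoxy)-2-[2-methoxy-4-(prop-2-yn-1-yloxy)phenoxy]benzaldehyde | C#CCOc1ccc(Oc2c(OC)c(OC)cc(OCOC)c2C=O)c(OC)c1 | intermediate
11 | ethyl 2-(diphenoxyphosphoryl)acetate | CCOC(=O)CP(=O)(Oc1ccccc1)Oc1ccccc1 | starting material
12 | ethyl (2Z)-3-{3,4-dimethoxy-6-(methoxymethoxy)-2-[2-methoxy-4-(prop-2-yn-1-yloxy)phenoxy]phenyl}prop-2-enoate | CCOC(=O)/C=C\c1c(OCOC)cc(OC)c(OC)c1Oc1ccc(OCC#C)cc1OC | intermediate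
13 | ethyl (2Z)-3-{6-hydroxy-3,4-dimethoxy-2-[2-methoxy-4-(prop-2-yn-1-yloxy)phenoxy]phenyl}prop-2-enoate | CCOC(=O)/C=C\c1c(O)cc(OC)c(OC)c1Oc1ccc(OCC#C)cc1OC | intermediate
14 | 5-[2-methoxy-4-(prop-2-yn-1-yloxy)phenoxy]-6,7-dimethoxy-2H-chromen-2-one | C#CCOc1ccc(Oc2c(OC)c(OC)cc3oc(=O)ccc23)c(OC)c1 | intermediate
15 | 5-{[6-methoxy-4-oxo-3-(propa-1,2-dien-1-yl)cyclohexa-1,5-dien-1-yl]oxy}-6,7-dimethoxy-2H-chromen-2-one (racemic, transient) | C=C=CC1C=C(Oc2c(OC)c(OC)cc3oc(=O)ccc23)C(OC)=CC1=O | intermediate
16 | 5-[4-hydroxy-2-methoxy-5-(propa-1,2-dien-1-yl)phenoxy]-6,7-dimethoxy-2H-chromen-2-one | C=C=Cc1cc(Oc2c(OC)c(OC)cc3oc(=O)ccc23)c(OC)cc1O | intermediate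
17 | 5-{[(3Z)-6-methoxy-4-oxo-3-(prop-2-en-1-ylidene)cyclohexa-1,5-dien-1-yl]oxy}-6,7-dimethoxy-2H-chromen-2-one | C=C/C=C1/C=C(Oc2c(OC)c(OC)cc3oc(=O)ccc23)C(OC)=CC1=O | intermediate
18 | 5-[(7-methoxy-2H-chromen-6-yl)oxy]-6,7-dimethoxy-2H-chromen-2-one | COc1cc2OCC=Cc2cc1Oc1c(OC)c(OC)cc2oc(=O)ccc12 | intermediate
19 | 5-[(7-methoxy-2-oxo-2H-chromen-6-yl)oxy]-6,7-dimethoxy-2H-chromen-2-one | COc1cc2oc(=O)ccc2cc1Oc1c(OC)c(OC)cc2oc(=O)ccc12 | intermediate
20 | 5-[(7-hydroxy-2-oxo-2H-chromen-6-yl)oxy]-6,7-dihydroxy-2H-chromen-2-one | O=c1ccc2cc(Oc3c(O)c(O)cc4oc(=O)ccc34)c(O)cc2o1 | target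

## Step count

Total step count: 9.
Longest linear sequence: 8 steps (1, 2, 4, 5, 6, 7, 8, 9) from 1. Step 3 is a one-step side branch.

## Steps most likely to fail

**Step 7.**
- What may go wrong: part of the sigmatropic shift may run to C-8 and lead to the angular chromene. The electron-rich chromene may also oligomerise during long heating at 210 °C.
- Fallback (sets out from 14, returns at 18): the pericyclic cascade is replaced by π-acid catalysis with Ph3PAuNTf2 (monovalent gold, 2–5 mol %) in CH2Cl2 at rt.
- The gold-bound alkyne is attacked by the arene in a 6-endo-dig hydroarylation of Friedel–Crafts type. Ring closure is then steered to the carbon para to the methoxy donor (C-4a), steric discrimination is sharper at room temperature, and no thermal stress arises. No new compound is made.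

**Step 4.**
- What may go wrong: addition to a fluoroarene that carries three donor oxygens and two ortho neighbours may be sluggish. Prolonged heating with carbonate may then bring base-induced propargyl-to-allenyl isomerisation or addition of the acetylide to the aldehyde.
- Fallback (sets out from 6, returns at 14): the roles of the two rings are exchanged, so that the donor-rich ring becomes the nucleophile and the electrophile is a para-fluorobenzaldehyde with a single donor.
- Sodium benzyl oxide (BnOH, NaH, DMF, rt → 60 °C) is a smaller and much stronger nucleophile than a phenoxide. It should displace fluoride from 6 to give 2-(benzyloxy)-3,4-dimethoxy-6-(methoxymethoxy)benzaldehyde F1.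
- Olefination with 11 as in step 5 gives ethyl (2Z)-3-[2-(benzyloxy)-3,4-dimethoxy-6-(methoxymethoxy)phenyl]prop-2-enoate F2.
- Dilute HCl in THF gives, through ethyl (2Z)-3-[2-(benzyloxy)-6-hydroxy-3,4-dimethoxyphenyl]prop-2-enoate F3, the lactone 5-(benzyloxy)-6,7-dimethoxy-2H-chromen-2-one F4.
- Hydrogenolysis (H2, Pd/C, EtOAc, stopped after one equivalent) gives 5-hydroxy-6,7-dimethoxy-2H-chromen-2-one F5.
- The phenoxide of F5 (K2CO3, DMF, 100 °C) substitutes commercial 4-fluoro-3-methoxybenzaldehyde para to its formyl group to give 4-[(6,7-dimethoxy-2-oxo-2H-chromen-5-yl)oxy]-3-methoxybenzaldehyde F6.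
- Baeyer–Villiger oxidation (mCPBA, CH2Cl2) gives 4-[(6,7-dimethoxy-2-oxo-2H-chromen-5-yl)oxy]-3-methoxyphenyl formate F7.
- Mild hydrolysis (KHCO3, aq MeOH) gives 5-(4-hydroxy-2-methoxyphenoxy)-6,7-dimethoxy-2H-chromen-2-one F8, and Williamson alkylation with 8 (K2CO3, acetone) gives 14.

**Step 1.**
- What may go wrong: lithiation may stray to C-5 beside the 4-methoxy group, n-BuLi may attack the C–F carbon, or peroxide may over-oxidise the product by a Dakin reaction.
- Fallback (sets out from 1, returns at 5): organolithium chemistry is replaced by catalytic, imine-directed C–H borylation.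
- Condensation of 1 with tert-butylamine (MgSO4, CH2Cl2) gives (E)-N-tert-butyl-1-(2-fluoro-3,4-dimethoxyphenyl)methanimine F9.
- [Ir(OMe)(cod)]2, 8-aminoquinoline and B2pin2 in THF at 80 °C should borylate the only C–H ortho to the imine, giving (E)-N-tert-butyl-1-[2-fluoro-3,4-dimethoxy-6-(4,4,5,5-tetramethyl-1,3,2-dioxaborolan-2-yl)phenyl]methanimine F10.
- Mild aqueous acid gives 2-fluoro-3,4-dimethoxy-6-(4,4,5,5-tetramethyl-1,3,2-dioxaborolan-2-yl)benzaldehyde F11.
- Trimethylamine N-oxide in THF oxidises the C–B bond without any peroxide, so no Dakin pathway is open, and aqueous work-up gives 5.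

## Further compounds

F0 | step 7 | none | none
F1 | step 4 | 2-(benzyloxy)-3,4-dimethoxy-6-(methoxymethoxy)benzaldehyde | COCOc1cc(OC)c(OC)c(OCc2ccccc2)c1C=O
F2 | step 4 | ethyl (2Z)-3-[2-(benzyloxy)-3,4-dimethoxy-6-(methoxymethoxy)phenyl]prop-2-enoate | CCOC(=O)/C=C\c1c(OCOC)cc(OC)c(OC)c1OCc1ccccc1
F3 | step 4 | ethyl (2Z)-3-[2-(benzyloxy)-6-hydroxy-3,4-dimethoxyphenyl]prop-2-enoate | CCOC(=O)/C=C\c1c(O)cc(OC)c(OC)c1OCc1ccccc1
F4 | step 4 | 5-(benzyloxy)-6,7-dimethoxy-2H-chromen-2-one | COc1cc2oc(=O)ccc2c(OCc2ccccc2)c1OC
F5 | step 4 | 5-hydroxy-6,7-dimethoxy-2H-chromen-2-one | COc1cc2oc(=O)ccc2c(O)c1OC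
F6 | step 4 | 4-[(6,7-dimethoxy-2-oxo-2H-chromen-5-yl)oxy]-3-methoxybenzaldehyde | COc1cc(C=O)ccc1Oc1c(OC)c(OC)cc2oc(=O)ccc12
F7 | step 4 | 4-[(6,7-dimethoxy-2-oxo-2H-chromen-5-yl)oxy]-3-methoxyphenyl formate | COc1cc(OC=O)ccc1Oc1c(OC)c(OC)cc2oc(=O)ccc12
F8 | step 4 | 5-(4-hydroxy-2-methoxyphenoxy)-6,7-dimethoxy-2H-chromen-2-one | COc1cc(O)ccc1Oc1c(OC)c(OC)cc2oc(=O)ccc12
F9 | step 1 | (E)-N-tert-butyl-1-(2-fluoro-3,4-dimethoxyphenyl)methanimine | COc1ccc(/C=N/C(C)(C)C)c(F)c1OC
F10 | step 1 | (E)-N-tert-butyl-1-[2-fluoro-3,4-dimethoxy-6-(4,4,5,5-tetramethyl-1,3,2-dioxaborolan-2-yl)phenyl]methanimine | COc1cc(B2OC(C)(C)C(C)(C)O2)c(/C=N/C(C)(C)C)c(F)c1OC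
F11 | step 1 | 2-fluoro-3,4-dimethoxy-6-(4,4,5,5-tetramethyl-1,3,2-dioxaborolan-2-yl)benzaldehyde | COc1cc(B2OC(C)(C)C(C)(C)O2)c(C=O)c(F)c1OC
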